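## The problem

Compound 34 is a cis-fused decalin. With clerodane labels, ring A is C10–C1–C2–C3–C4–C5 and ring B is C5–C10; C18 is the methylene on C4, C19 the methyl on C5, C17 the methyl on C8, C20 the methyl on C9, the acetate is on C7, and the chain C11–C15 (methyl C16 on C13, acid C15) is on C9. Ring B and the ring fusion carry five contiguous stereocentres (C5, C10, C9, C8, C7), two of them quaternary (C5, C9) and separated only by C10; a sixth, C13, sits on the chain, four bonds from the nearest ring centre. Nothing on the rings can reach C13, so it has to be bought. C8 and C9, with their cis methyls, are best set together before any ring exists; C8 can then steer C7 (Felkin–Anh addition to a C7 aldehyde), the C7–C9 substituents can steer C10 through a chair-like ring B, and C10 with the axial C20 can steer C5. Ring A is the fragile part: the enol of a 2,3-dione (a diosphenol) cross-conjugated with an exocyclic methylene ketone, which will not survive nucleophiles, strong base or oxidants, next to a base-labile secondary acetate and a free acid. Two traps follow: the enol OH would outrun the hindered C7 hydroxyl in a late acetylation, and a 2,3-dione flanked by two CH2 groups (C1, C4) offers no sound way to place C18 on C4 and not on C1. The opening is that ring A is a cyclohexane with vicinal oxygens on C2 and C3, which is what an α-ketol ring enlargement of a 1-hydroxycyclopentanecarbaldehyde delivers: ring A is a cyclopentanone (C3 between C1 and C4) plus one formyl carbon, C2.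

## Retrosynthesis

**34 to 31 (C4=C18, C2=O, O–tBu).** The acid is released last from tert-butyl ester 33 with acid, which leaves only volatile by-products beside the sensitive ring A. Ring A of 33 is traced to acyloin 31, which already carries C18 as an acetoxymethyl group on C4 and the C7 acetate. Oxidation gives dione 32, β-elimination of acetate makes C4=C18, and the dione can then enolise only towards C1. Against methylenating a bare dione at the end, this fixes the C1/C4 question early and never exposes a free enol to acetylation.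

**31 to 30 (C1–C2, the key cut).** Breaking C1–C2 and re-joining C1 to C3 contracts ring A to the cis-hydrindane hydroxy aldehyde 30. The forward 1,2-shift needs no lasting selectivity: either ring bond of C3 may migrate and either carbinol epimer may react, because all acyloins give dione 32. Compared with cuts that close ring A by C–C bond formation, this one hands over a five-membered ring that a single cyclocarbonylation can make together with ring B.

**30 to 25 (formyl carbon C2, protecting-group exchange).** The formyl group comes from ozonolysis of the vinyl carbinol 28, and the vinyl from addition to ketone 25. The silyl ethers of 26 are exchanged for the two acetates (via triol 27) at the carbinol stage, where the only other hydroxyl is tertiary and unreactive. The forward steps ask for clean 1,2-addition to a hindered, enolisable cyclopentanone.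

**25 to 22 (C5–C19 and C4–C18).** Silyl ether 25 comes from hydroxymethyl ketone 24, and both new carbons go back to the hydrindenone 22. Conjugate addition of a methyl cuprate at C5 generates the C3=C4 enolate and no other, and formaldehyde traps it at C4. This is the one point in the synthesis where C4 and C1 differ without effort, which is why C18 enters here. The addition must occur on the face of H-10 to give the cis fusion.

**22 to 20 (C5–C10, C1–C3, C3–C4).** The enone is the Pauson–Khand product of the 1,7-enyne 20. Three bonds and both rings fall away in one cut, leaving an acyclic chain. The forward reaction must set C10; a chair with OTBS, C17 and the side chain equatorial should do so.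

**20 to 13 + 14 (C6–C7; C15 oxidation level).** The C15 ester of 20 is made from the primary silyl ether of 17 (via alcohol 18 and acid 19) once no hydride or enolate step remains. The homopropargylic alcohol 16 is cut at C6–C7 into aldehyde 13 and propargyl bromide 14. The forward addition must be Felkin-selective; C9, a quaternary carbon, is the large group.

**13 to 9 (C8–C9).** Aldehyde 13 is the oxidation-level-adjusted form (via alcohol 12) of acid 11. The C8–C9 bond, with both stereocentres, is the product of a [3,3] shift of allyl propanoate 9. This replaces the hardest bond of the molecule (tertiary to quaternary) by an ester C–O bond. The forward reaction needs a pure E alkene, an enolate with methyl cis to the O-metal bond, and a chiral controller for the absolute sense.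

**9 to 1.** Ester 9 is made from allylic alcohol 7 and propanoyl chloride 8. Alcohol 7 comes from alkyne 5 by methylalumination and hydroxymethylation (C20, C1), the alkyne from aldehyde 4, and the aldehyde from the silyl ether 2 of (R)-citronellol 1, whose stereocentre is C13 and whose carbinol carbon is C15.

## Roads not taken

**Alternative 1:** The cut goes through C5–C10 and C8–C9. The acyclic trienone A1 holds a 2-silyloxydiene (C5–C8) tied through C4–C1 to a keto-enoate (C9=C10). An intramolecular Diels–Alder reaction under a chiral N-protonated oxazaborolidine Lewis acid would give the cis-octalin silyl enol ether A2 with C5, C8, C9 and C10 set at once.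
- Merits: both rings and four stereocentres in one catalytic asymmetric step. In step count to the bicycle, and in using a catalytic rather than a stoichiometric chiral controller, it is better than the chosen plan.
- Weak points: the cycloaddition must join two fully substituted termini (C5, with a methyl forced inside the diene, and C9), the slowest regime for such reactions and one in which the acid catalyst may simply desilylate the dienol ether. Three alkene geometries in A1, one a Z silyl enol ether, must be pure. A2 is oxygenated at C1, not C2/C3, and carries only C11 of the chain, so ring A needs an oxygen transposition and C12–C15 with the remote C13 centre must be added later.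
- Comparison: the chosen plan is longer to the bicycle, but its ring A oxygens arrive in place through the ring enlargement and C13 comes with the first starting material.

**Alternative 2:** The cut is C1–C10. The prochiral cyclohexadienone A3 carries on C5 the methyl and a 2,3-dioxobutyl chain; an amine–thiourea catalyst derived from 9-amino-9-deoxy-epi-quinine would enolise the terminal methyl (C1) and add it to C10 of one enantiotopic enone arm, giving the cis-fused dione A4.
- Merits: very short, catalytic, and ring A is at the dione level with the C5/C10 fusion set. For ring A alone it is better than the chosen plan.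
- Weak points: A4 has none of ring B's substituents. The remaining enone has its oxygen on C8, not C7, so a carbonyl transposition is needed. The quaternary C9 (methyl and chain, between C10 and C8), the C8 methyl and C13 must be built with stereocontrol while a free, more acidic 1,2-dione sits in ring A. The C1/C4 problem for C18 is untouched.
- Comparison: the chosen plan spends its steps on ring B before any ring exists, where acyclic [3,3] control is reliable, and keeps the dione out of the flask until the end.

**Alternative 3:** The cut is C5–C19 and C4–C18 on a decalin. Me2CuLi would add C19 to C5 of the octalone A5 (enone C4=C5–C3=O, ring B complete) and the C3 enolate would be trapped at C4 by Eschenmoser's salt, whose amine is eliminated to give the methylene ketone A6.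
- Merits: two carbons and the cis fusion in one pot with unambiguous C4 regiochemistry and no ring enlargement. On this point it is as good as the chosen plan, which takes over the same logic (the cuprate-derived enolate, here trapped with formaldehyde).
- Weak points: A6 lacks the C2 oxygen, which would have to be introduced next to a reactive methylene ketone, the kind of late oxidation ring A tolerates worst. A5 needs a six-membered enone annulated next to the quaternary C9, and no step as convergent as the enyne cyclocarbonylation makes it. Conjugate addition to a β,β-disubstituted octalone is slower and its facial bias less dependable than on a hydrindenone.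
- Comparison: the chosen plan sets against the shorter ring A carbon work the fact that C2 arrives already oxygenated.

Key step: step 21

Remarks on the chemistry:
- Atom labels in all names and comments are the clerodane labels defined above.
- C4 (from step 15), C3 (from step 17) and C2 (from step 21) are formed without control and are carried as epimer mixtures; all three become sp2 by step 22.
- Assumption: the (S,S)-configured bromoborane of step 6 is taken to deliver the (2S,3R) acid 11; its facial sense on a 3,3-disubstituted allyl ester is not secured by analogy, and the (R,R) antipode is used instead, with nothing else changed, if the sense is opposite.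

## Route

Step 1
Reactants: 1 (R)-citronellol
Product: 2 (R)-tert-butyl[(3,7-dimethyloct-6-en-1-yl)oxy]dimethylsilane
Conditions: TBSCl, imidazole, CH2Cl2, rt
Reagents that add atoms: tert-butyldimethylsilyl chloride, CC(C)(C)[Si](C)(C)Cl
Why: Routine silylation of a primary alcohol; the ether masks the future C15 oxygen through the organometallic, enolate and hydride steps.

Step 2
Reactants: 2 (R)-tert-butyl[(3,7-dimethyloct-6-en-1-yl)oxy]dimethylsilane
Product: 4 (4R)-6-[(tert-butyldimethylsilyl)oxy]-4-methylhexanal, via secondary ozonide 3 (not isolated)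
Conditions: O3, CH2Cl2, −78 °C; PPh3, −78 °C to rt
Reagents that add atoms: ozone, [O-][O+]=O
Why: Ozonolysis with reductive work-up cleaves the only alkene; the aldehyde carbon becomes C9 and the stereocentre (C13) is untouched.

Step 3
Reactants: 4 (4R)-6-[(tert-butyldimethylsilyl)oxy]-4-methylhexanal
Product: 5 (3R)-tert-butyldimethyl[(3-methylhept-6-yn-1-yl)oxy]silane
Conditions: dimethyl (1-diazo-2-oxopropyl)phosphonate, K2CO3, MeOH, 0 °C to rt
Reagents that add atoms: dimethyl (1-diazo-2-oxopropyl)phosphonate, COP(=O)(OC)C(=[N+]=[N-])C(C)=O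
Why: Ohira–Bestmann (Seyferth–Gilbert) homologation of an aldehyde with no stereocentre in the α-position; the new terminal carbon is C10.

Step 4
Reactants: 5 (3R)-tert-butyldimethyl[(3-methylhept-6-yn-1-yl)oxy]silane
Product: 7 (2E,6R)-8-[(tert-butyldimethylsilyl)oxy]-3,6-dimethyloct-2-en-1-ol, via alkenyldimethylalane 6 (not isolated)
Conditions: Me3Al, Cp2ZrCl2 (cat.), CH2Cl2, 0 °C to rt; n-BuLi, THF, −78 °C; (CH2O)n, −78 °C to rt
Reagents that add atoms: trimethylaluminium, C[Al](C)C; paraformaldehyde (as formaldehyde), C=O
Why: Zirconium-catalysed methylalumination adds methyl (C20) and aluminium syn across the terminal alkyne with methyl on the internal carbon, and the aluminate is hydroxymethylated with retention, so the E trisubstituted alkene should form as one geometric isomer.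

Step 5
Reactants: 7 (2E,6R)-8-[(tert-butyldimethylsilyl)oxy]-3,6-dimethyloct-2-en-1-ol; 8 propanoyl chloride
Product: 9 (2E,6R)-8-[(tert-butyldimethylsilyl)oxy]-3,6-dimethyloct-2-en-1-yl propanoate
Conditions: pyridine, 4-(dimethylamino)pyridine (cat.), CH2Cl2, 0 °C
Reagents that add atoms: none
Why: Acylation of a primary allylic alcohol; the propanoate supplies C7, C8 and C17.

Step 6
Reactants: 9 (2E,6R)-8-[(tert-butyldimethylsilyl)oxy]-3,6-dimethyloct-2-en-1-yl propanoate
Product: 11 (2S,3R,6R)-8-[(tert-butyldimethylsilyl)oxy]-3-ethenyl-2,3,6-trimethyloctanoic acid, via boron ketene acetal 10 (not isolated)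
Conditions: (4S,5S)-2-bromo-1,3-bis{[3,5-bis(trifluoromethyl)phenyl]sulfonyl}-4,5-diphenyl-1,3,2-diazaborolidine, iPr2NEt, CH2Cl2, −78 °C; then −20 to 4 °C, several days; aq. work-up
Reagents that add atoms: none
Why: Enantioselective ester-enolate (Ireland–)Claisen rearrangement of a chiral boron enolate, known for E 3-methylalk-2-enyl esters forming a quaternary centre. The hindered amine in CH2Cl2 gives the enolate with methyl cis to O–B, which with the E alkene in a chair places C17 and the chain equatorial and C20 axial, the C8/C9 relationship of the target (C17 and C20 cis on ring B). The C2-symmetric sulfonamide ligand chooses the face and so sets both centres in the absolute sense.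

Step 7
Reactants: 11 (2S,3R,6R)-8-[(tert-butyldimethylsilyl)oxy]-3-ethenyl-2,3,6-trimethyloctanoic acid
Product: 12 (2S,3R,6R)-8-[(tert-butyldimethylsilyl)oxy]-3-ethenyl-2,3,6-trimethyloctan-1-ol
Conditions: LiAlH4, THF, 0 °C to rt
Reagents that add atoms: none
Why: Hydride reduction of a carboxylic acid; the vinyl group and silyl ether are inert.

Step 8
Reactants: 12 (2S,3R,6R)-8-[(tert-butyldimethylsilyl)oxy]-3-ethenyl-2,3,6-trimethyloctan-1-ol
Product: 13 (2S,3R,6R)-8-[(tert-butyldimethylsilyl)oxy]-3-ethenyl-2,3,6-trimethyloctanal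
Conditions: Dess–Martin periodinane, CH2Cl2, 0 °C to rt
Reagents that add atoms: none
Why: Neutral Dess–Martin oxidation; C8 sits beside a quaternary carbon and should not epimerise under these conditions.

Step 9
Reactants: 13 (2S,3R,6R)-8-[(tert-butyldimethylsilyl)oxy]-3-ethenyl-2,3,6-trimethyloctanal; 14 propargyl bromide
Product: 16 (4S,5S,6R,9R)-11-[(tert-butyldimethylsilyl)oxy]-6-ethenyl-5,6,9-trimethylundec-1-yn-4-ol, via allenylzinc bromide 15 (not isolated)
Conditions: Zn, THF, 0 °C; aq. NH4Cl
Reagents that add atoms: none
Why: Barbier propargylation through the allenylzinc reagent (SE2') gives the homopropargylic alcohol. Felkin–Anh addition anti to the quaternary C9, with the C17 methyl on the oxygen side, gives the 7S centre (C7–O and C17 trans on the future ring).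

Step 10
Reactants: 16 (4S,5S,6R,9R)-11-[(tert-butyldimethylsilyl)oxy]-6-ethenyl-5,6,9-trimethylundec-1-yn-4-ol
Product: 17 (4S,5S,6R,9R)-4,11-bis[(tert-butyldimethylsilyl)oxy]-6-ethenyl-5,6,9-trimethylundec-1-yne
Conditions: TBSOTf, 2,6-lutidine, CH2Cl2, −78 to 0 °C
Reagents that add atoms: tert-butyldimethylsilyl trifluoromethanesulfonate, CC(C)(C)[Si](C)(C)OS(=O)(=O)C(F)(F)F
Why: Silyl triflate silylation of a hindered secondary alcohol; the bulky ether also helps the later chair preference in ring B formation.

Step 11
Reactants: 17 (4S,5S,6R,9R)-4,11-bis[(tert-butyldimethylsilyl)oxy]-6-ethenyl-5,6,9-trimethylundec-1-yne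
Product: 18 (3R,6R,7S,8S)-8-[(tert-butyldimethylsilyl)oxy]-6-ethenyl-3,6,7-trimethylundec-10-yn-1-ol
Conditions: camphorsulfonic acid (cat.), MeOH–CH2Cl2, 0 °C
Reagents that add atoms: none
Why: Acid-catalysed methanolysis removes a primary TBS ether much faster than a hindered secondary one, a standard differentiation.

Step 12
Reactants: 18 (3R,6R,7S,8S)-8-[(tert-butyldimethylsilyl)oxy]-6-ethenyl-3,6,7-trimethylundec-10-yn-1-ol
Product: 19 (3R,6R,7S,8S)-8-[(tert-butyldimethylsilyl)oxy]-6-ethenyl-3,6,7-trimethylundec-10-ynoic acid
Conditions: TEMPO (2,2,6,6-tetramethylpiperidin-1-oxyl, cat.), PhI(OAc)2, MeCN–H2O, rt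
Reagents that add atoms: water, O
Why: Nitroxyl-catalysed oxidation of a primary alcohol through the aldehyde hydrate to the acid; alkyne, alkene and silyl ether are tolerated.

Step 13
Reactants: 19 (3R,6R,7S,8S)-8-[(tert-butyldimethylsilyl)oxy]-6-ethenyl-3,6,7-trimethylundec-10-ynoic acid
Product: 20 tert-butyl (3R,6R,7S,8S)-8-[(tert-butyldimethylsilyl)oxy]-6-ethenyl-3,6,7-trimethylundec-10-ynoate
Conditions: tert-butyl 2,2,2-trichloroacetimidate, CH2Cl2–cyclohexane, rt
Reagents that add atoms: tert-butyl 2,2,2-trichloroacetimidate, CC(C)(C)OC(=N)C(Cl)(Cl)Cl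
Why: Imidate esterification under near-neutral conditions; the tert-butyl ester resists cuprate, organocerium and fluoride and is removed at the end by acid alone.

Step 14
Reactants: 20 tert-butyl (3R,6R,7S,8S)-8-[(tert-butyldimethylsilyl)oxy]-6-ethenyl-3,6,7-trimethylundec-10-ynoate
Product: 22 hydrindenone: tert-butyl (3R)-5-[(5S,6S,7R,7aS)-5-[(tert-butyldimethylsilyl)oxy]-6,7-dimethyl-2-oxo-2,4,5,6,7,7a-hexahydro-1H-inden-7-yl]-3-methylpentanoate, via alkyne–Co2(CO)6 complex 21 (not isolated)
Conditions: Co2(CO)8, CH2Cl2, rt; N-methylmorpholine N-oxide, 0 °C to rt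
Reagents that add atoms: Co2(CO)8 (delivers one CO), O=C=[Co](=C=O)(=C=O)(=C=O)[Co](=C=O)(=C=O)(=C=O)=C=O
Why: Intramolecular Pauson–Khand [2+2+1] of a 1,7-enyne, helped by the quaternary C9; the tether fixes the regiochemistry (C5 is the β-carbon). Ring B should close through a chair with OTBS, C17 and the chain equatorial and C20 axial, which puts H-10 trans to C20 as required.

Step 15
Reactants: 22 hydrindenone (7S,8S,9R,10S,13R)
Product: 24 4-(hydroxymethyl) cis-hydrindan-3-one (5S,7S,8S,9R,10R,13R; C4 epimers), via lithium enolate 23 (not isolated)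
Conditions: Me2CuLi (from CuI, MeLi), Et2O, −20 to 0 °C; CH2O (gas), THF, −78 to −40 °C; aq. NH4Cl
Reagents that add atoms: lithium dimethylcuprate, [Li+].C[Cu-]C; formaldehyde, C=O
Why: Cuprate conjugate addition followed by aldol trapping of the regiodefined enolate. The methyl (C19) enters C5 on the face of H-10, away from C9 and its axial C20, giving the cis fusion. The enolate exists only as C3=C4, so formaldehyde puts C18 on C4 and nowhere else; the C4 configuration is immaterial.

Step 16
Reactants: 24 4-(hydroxymethyl) cis-hydrindan-3-one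
Product: 25 4-[(tert-butyldimethylsilyloxy)methyl] cis-hydrindan-3-one (5S,7S,8S,9R,10R,13R; C4 epimers)
Conditions: TBSCl, imidazole, DMF, rt
Reagents that add atoms: tert-butyldimethylsilyl chloride, CC(C)(C)[Si](C)(C)Cl
Why: Mild silylation of the primary alcohol blocks retro-aldol and β-elimination during the organometallic addition.

Step 17
Reactants: 25 4-[(tert-butyldimethylsilyloxy)methyl] cis-hydrindan-3-one
Product: 26 3-ethenyl-3-hydroxy cis-hydrindane bis-silyl ether (5S,7S,8S,9R,10R,13R; C3 and C4 epimers)
Conditions: CH2=CHMgBr, CeCl3, THF, −78 °C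
Reagents that add atoms: vinylmagnesium bromide, C=C[Mg]Br
Why: Organocerium 1,2-addition to a hindered, enolisable ketone; the low basicity suppresses enolisation and β-elimination and the tert-butyl ester is not attacked at −78 °C. The C3 configuration is immaterial.

Step 18
Reactants: 26 3-ethenyl-3-hydroxy cis-hydrindane bis-silyl ether
Product: 27 triol: 3-ethenyl-4-(hydroxymethyl) cis-hydrindane-3,7-diol (5S,7S,8S,9R,10R,13R; C3 and C4 epimers)
Conditions: Bu4NF, THF, rt to 40 °C
Reagents that add atoms: none
Why: Fluoride cleaves both silyl ethers; no ketone is present, so the basic medium cannot trigger retro-aldol or elimination.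

Step 19
Reactants: 27 triol
Product: 28 diacetate: 7-acetoxy-4-(acetoxymethyl)-3-ethenyl cis-hydrindan-3-ol (5S,7S,8S,9R,10R,13R; C3 and C4 epimers)
Conditions: Ac2O, pyridine, 4-(dimethylamino)pyridine (cat.), CH2Cl2, 0 °C to rt
Reagents that add atoms: acetic anhydride, CC(=O)OC(C)=O
Why: The primary C18 and secondary C7 hydroxyls are acetylated while the hindered tertiary allylic C3 hydroxyl stays free. The C7 acetate of the target is installed before any enol exists, and the C18 acetate is the leaving group for the final elimination.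

Step 20
Reactants: 28 diacetate
Product: 30 hydroxy aldehyde: 7-acetoxy-4-(acetoxymethyl)-3-hydroxy cis-hydrindane-3-carbaldehyde (5S,7S,8S,9R,10R,13R; C3 and C4 epimers), via secondary ozonide 29 (not isolated)
Conditions: O3, CH2Cl2, −78 °C; PPh3, −78 °C to rt; used crude
Reagents that add atoms: ozone, [O-][O+]=O
Why: Ozonolysis of the only alkene turns the vinyl group into the formyl carbon C2; tertiary vinyl carbinols are standard precursors of α-hydroxy aldehydes.

Step 21
Reactants: 30 hydroxy aldehyde
Product: 31 acyloin: 7-acetoxy-4-(acetoxymethyl)-2-hydroxy cis-decalin-3-one tert-butyl ester (5S,7S,8S,9R,10R,13R; C2 and C4 epimers)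
Conditions: BF3·OEt2, CH2Cl2, −40 to 0 °C
Reagents that add atoms: none
Why: BF3 binds the aldehyde oxygen and the neighbouring hydroxyl; as the C3–O bond becomes a carbonyl, the ring bond C3–C1 shifts to the formyl carbon, so C1–C2 forms and the cyclopentane grows into cyclohexane ring A with C3 as ketone and C2 as carbinol. This is the α-ketol (acyloin) rearrangement in its ring-enlarging form, as in the D-homoannulation of 17-hydroxy-20-keto steroids and the expansion of 1-hydroxycycloalkanecarbaldehydes. Ring A is thus closed not by a cyclisation but by a suprafacial 1,2-alkyl shift inside the existing ring, driven by the change of an aldehyde into a ketone and the relief of cyclopentane strain. The only new stereocentre, C2, is uncontrolled and need not be controlled, because it becomes sp2 in step 22; all C3 and C4 epimers of 30 are usable. No lasting regioselectivity is needed: migration of the less encumbered C1 is expected, but if C4 migrates the 3-hydroxy-2-ketone forms, and both acyloins give the same 2,3-dione. What is needed is chemoselectivity, and the substrate provides it: the hydroxy aldehyde is the only chelating 1,2-dioxygen array, the acetates tolerate BF3 at low temperature, and the tert-butyl ester is protected by keeping the reaction at or below 0 °C.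

Step 22
Reactants: 31 acyloin
Product: 33 tert-butyl (3R)-5-[(1R,2S,3S,4aS,8aR)-3-(acetyloxy)-7-hydroxy-1,2,4a-trimethyl-5-methylidene-6-oxo-1,2,3,4,4a,5,6,8a-octahydronaphthalen-1-yl]-3-methylpentanoate, via 2,3-dione 32 (not isolated)
Conditions: Dess–Martin periodinane, CH2Cl2, 0 °C to rt; then Et3N, 0 °C
Reagents that add atoms: none
Why: Dess–Martin oxidation of the acyloin (either regioisomer) gives the 2,3-dione, whose C4–H lies between a carbonyl and the acetoxymethyl group; Et3N then causes E1cB loss of acetate to the C4=C18 methylene ketone. With C4 and C5 now free of hydrogen the dione can enolise only towards C1, which is the diosphenol of the target.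

Step 23
Reactants: 33 tert-butyl ester of the target
Product: 34 (3R)-5-[(1R,2S,3S,4aS,8aR)-3-(acetyloxy)-7-hydroxy-1,2,4a-trimethyl-5-methylidene-6-oxo-1,2,3,4,4a,5,6,8a-octahydronaphthalen-1-yl]-3-methylpentanoic acid (CNP0257844.1)
Conditions: CF3CO2H–CH2Cl2 (1:4), 0 °C to rt; evaporate
Reagents that add atoms: none
Why: Acidolysis of the tert-butyl ester (loss of 2-methylpropene) needs no nucleophile or base, so the acetate, the enol and the methylene ketone are left alone; the exocyclic alkene cannot migrate because C5 is quaternary.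

## Compound list

1 | (R)-citronellol, (3R)-3,7-dimethyloct-6-en-1-ol | CC(C)=CCC[C@@H](C)CCO | starting material
2 | (R)-tert-butyl[(3,7-dimethyloct-6-en-1-yl)oxy]dimethylsilane | CC(C)=CCC[C@@H](C)CCO[Si](C)(C)C(C)(C)C | intermediate
3 | secondary ozonide of 2 (3,3-dimethyl-1,2,4-trioxolane carrying the (3R)-5-silyloxy-3-methylpentyl chain) | CC1(C)OOC(CC[C@@H](C)CCO[Si](C)(C)C(C)(C)C)O1 | intermediate (not isolated)
4 | (4R)-6-[(tert-butyldimethylsilyl)oxy]-4-methylhexanal | O=CCC[C@@H](C)CCO[Si](C)(C)C(C)(C)C | intermediate
5 | (3R)-tert-butyldimethyl[(3-methylhept-6-yn-1-yl)oxy]silane | C#CCC[C@@H](C)CCO[Si](C)(C)C(C)(C)C | intermediate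
6 | dimethyl[(1E,5R)-7-(tert-butyldimethylsilyloxy)-2,5-dimethylhept-1-en-1-yl]alane | C[Al](C)/C=C(\C)CC[C@@H](C)CCO[Si](C)(C)C(C)(C)C | intermediate (not isolated)
7 | (2E,6R)-8-[(tert-butyldimethylsilyl)oxy]-3,6-dimethyloct-2-en-1-ol | OC/C=C(\C)CC[C@@H](C)CCO[Si](C)(C)C(C)(C)C | intermediate
8 | propanoyl chloride | CCC(=O)Cl | starting material
9 | (2E,6R)-8-[(tert-butyldimethylsilyl)oxy]-3,6-dimethyloct-2-en-1-yl propanoate | CCC(=O)OC/C=C(\C)CC[C@@H](C)CCO[Si](C)(C)C(C)(C)C | intermediate
10 | O-boron ketene acetal of 9 (methyl cis to O–B; boron bound to the (S,S)-bis-sulfonamide ligand) | C/C=C(\OB1N(S(=O)(=O)c2cc(C(F)(F)F)cc(C(F)(F)F)c2)[C@@H](c2ccccc2)[C@H](c2ccccc2)N1S(=O)(=O)c1cc(C(F)(F)F)cc(C(F)(F)F)c1)OC/C=C(\C)CC[C@@H](C)CCO[Si](C)(C)C(C)(C)C | intermediate (not isolated)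
11 | (2S,3R,6R)-8-[(tert-butyldimethylsilyl)oxy]-3-ethenyl-2,3,6-trimethyloctanoic acid | C=C[C@@](C)(CC[C@@H](C)CCO[Si](C)(C)C(C)(C)C)[C@H](C)C(=O)O | intermediate
12 | (2S,3R,6R)-8-[(tert-butyldimethylsilyl)oxy]-3-ethenyl-2,3,6-trimethyloctan-1-ol | C=C[C@@](C)(CC[C@@H](C)CCO[Si](C)(C)C(C)(C)C)[C@H](C)CO | intermediate
13 | (2S,3R,6R)-8-[(tert-butyldimethylsilyl)oxy]-3-ethenyl-2,3,6-trimethyloctanal | C=C[C@@](C)(CC[C@@H](C)CCO[Si](C)(C)C(C)(C)C)[C@H](C)C=O | intermediate
14 | propargyl bromide (3-bromoprop-1-yne) | C#CCBr | starting material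
15 | allenylzinc bromide (propa-1,2-dien-1-ylzinc bromide) | C=C=C[Zn]Br | intermediate (not isolated)
16 | (4S,5S,6R,9R)-11-[(tert-butyldimethylsilyl)oxy]-6-ethenyl-5,6,9-trimethylundec-1-yn-4-ol | C=C[C@@](C)(CC[C@@H](C)CCO[Si](C)(C)C(C)(C)C)[C@H](C)[C@@H](O)CC#C | intermediate
17 | (4S,5S,6R,9R)-4,11-bis[(tert-butyldimethylsilyl)oxy]-6-ethenyl-5,6,9-trimethylundec-1-yne | C=C[C@@](C)(CC[C@@H](C)CCO[Si](C)(C)C(C)(C)C)[C@H](C)[C@@H](O[Si](C)(C)C(C)(C)C)CC#C | intermediate
18 | (3R,6R,7S,8S)-8-[(tert-butyldimethylsilyl)oxy]-6-ethenyl-3,6,7-trimethylundec-10-yn-1-ol | C=C[C@@](C)(CC[C@@H](C)CCO)[C@H](C)[C@@H](O[Si](C)(C)C(C)(C)C)CC#C | intermediate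
19 | (3R,6R,7S,8S)-8-[(tert-butyldimethylsilyl)oxy]-6-ethenyl-3,6,7-trimethylundec-10-ynoic acid | C=C[C@@](C)(CC[C@@H](C)CC(=O)O)[C@H](C)[C@@H](O[Si](C)(C)C(C)(C)C)CC#C | intermediate
20 | tert-butyl (3R,6R,7S,8S)-8-[(tert-butyldimethylsilyl)oxy]-6-ethenyl-3,6,7-trimethylundec-10-ynoate | C=C[C@@](C)(CC[C@@H](C)CC(=O)OC(C)(C)C)[C@H](C)[C@@H](O[Si](C)(C)C(C)(C)C)CC#C | intermediate
21 | hexacarbonyldicobalt complex of the alkyne of 20 | O=C=[Co]12(=C=O)(=C=O)[Co]3(=C=O)(=C=O)(=C=O)C1(C[C@H](O[Si](C)(C)C(C)(C)C)[C@@H](C)[C@](C)(CC[C@@H](C)CC(=O)OC(C)(C)C)C=C)C23 | intermediate (not isolated)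
22 | hydrindenone, tert-butyl (3R)-5-[(5S,6S,7R,7aS)-5-[(tert-butyldimethylsilyl)oxy]-6,7-dimethyl-2-oxo-2,4,5,6,7,7a-hexahydro-1H-inden-7-yl]-3-methylpentanoate | O=C1C[C@@H]2[C@@](C)(CC[C@@H](C)CC(=O)OC(C)(C)C)[C@H](C)[C@@H](O[Si](C)(C)C(C)(C)C)CC2=C1 | intermediate
23 | lithium C3=C4 enolate of the 5-methyl cis-hydrindan-3-one (5S,7S,8S,9R,10R,13R) | C1=C(O[Li])C[C@@H]2[C@@](C)(CC[C@@H](C)CC(=O)OC(C)(C)C)[C@H](C)[C@@H](O[Si](C)(C)C(C)(C)C)C[C@]12C | intermediate (not isolated)
24 | 4-(hydroxymethyl)-5-methyl cis-hydrindan-3-one, 7-OTBS, tert-butyl ester (5S,7S,8S,9R,10R,13R; C4 epimers) | OCC1C(=O)C[C@@H]2[C@@](C)(CC[C@@H](C)CC(=O)OC(C)(C)C)[C@H](C)[C@@H](O[Si](C)(C)C(C)(C)C)C[C@]12C | intermediate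
25 | 4-[(tert-butyldimethylsilyloxy)methyl] analogue of 24 (same descriptors; C4 epimers) | CC(C)(C)[Si](C)(C)OCC1C(=O)C[C@@H]2[C@@](C)(CC[C@@H](C)CC(=O)OC(C)(C)C)[C@H](C)[C@@H](O[Si](C)(C)C(C)(C)C)C[C@]12C | intermediate
26 | 3-ethenyl-3-hydroxy cis-hydrindane, 7-OTBS, 18-OTBS, tert-butyl ester (5S,7S,8S,9R,10R,13R; C3, C4 epimers) | CC(C)(C)[Si](C)(C)OCC1C(O)(C=C)C[C@@H]2[C@@](C)(CC[C@@H](C)CC(=O)OC(C)(C)C)[C@H](C)[C@@H](O[Si](C)(C)C(C)(C)C)C[C@]12C | intermediate
27 | triol: 3-ethenyl-4-(hydroxymethyl) cis-hydrindane-3,7-diol, tert-butyl ester (same descriptors; C3, C4 epimers) | OCC1C(O)(C=C)C[C@@H]2[C@@](C)(CC[C@@H](C)CC(=O)OC(C)(C)C)[C@H](C)[C@@H](O)C[C@]12C | intermediate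
28 | diacetate: 7-acetoxy-4-(acetoxymethyl)-3-ethenyl cis-hydrindan-3-ol, tert-butyl ester (same descriptors; C3, C4 epimers) | CC(=O)OCC1C(O)(C=C)C[C@@H]2[C@@](C)(CC[C@@H](C)CC(=O)OC(C)(C)C)[C@H](C)[C@@H](OC(C)=O)C[C@]12C | intermediate
29 | secondary ozonide of 28 (1,2,4-trioxolan-3-yl on C3) | CC(=O)OCC1C(O)(C3OOCO3)C[C@@H]2[C@@](C)(CC[C@@H](C)CC(=O)OC(C)(C)C)[C@H](C)[C@@H](OC(C)=O)C[C@]12C | intermediate (not isolated)
30 | hydroxy aldehyde: 7-acetoxy-4-(acetoxymethyl)-3-hydroxy cis-hydrindane-3-carbaldehyde, tert-butyl ester (5S,7S,8S,9R,10R,13R; C3, C4 epimers) | CC(=O)OCC1C(O)(C=O)C[C@@H]2[C@@](C)(CC[C@@H](C)CC(=O)OC(C)(C)C)[C@H](C)[C@@H](OC(C)=O)C[C@]12C | intermediate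
31 | acyloin: 7-acetoxy-4-(acetoxymethyl)-2-hydroxy cis-decalin-3-one, tert-butyl ester (5S,7S,8S,9R,10R,13R; C2, C4 epimers) | CC(=O)OCC1C(=O)C(O)C[C@@H]2[C@@](C)(CC[C@@H](C)CC(=O)OC(C)(C)C)[C@H](C)[C@@H](OC(C)=O)C[C@]12C | intermediate
32 | 7-acetoxy-4-(acetoxymethyl) cis-decalin-2,3-dione, tert-butyl ester (same descriptors; C4 epimers) | CC(=O)OCC1C(=O)C(=O)C[C@@H]2[C@@](C)(CC[C@@H](C)CC(=O)OC(C)(C)C)[C@H](C)[C@@H](OC(C)=O)C[C@]12C | intermediate (not isolated)
33 | tert-butyl (3R)-5-[(1R,2S,3S,4aS,8aR)-3-(acetyloxy)-7-hydroxy-1,2,4a-trimethyl-5-methylidene-6-oxo-1,2,3,4,4a,5,6,8a-octahydronaphthalen-1-yl]-3-methylpentanoate | C=C1C(=O)C(O)=C[C@@H]2[C@@](C)(CC[C@@H](C)CC(=O)OC(C)(C)C)[C@H](C)[C@@H](OC(C)=O)C[C@]12C | intermediate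
34 | (3R)-5-[(1R,2S,3S,4aS,8aR)-3-(acetyloxy)-7-hydroxy-1,2,4a-trimethyl-5-methylidene-6-oxo-1,2,3,4,4a,5,6,8a-octahydronaphthalen-1-yl]-3-methylpentanoic acid | C=C1C(=O)C(O)=C[C@@H]2[C@@](C)(CC[C@@H](C)CC(=O)O)[C@H](C)[C@@H](OC(C)=O)C[C@]12C | target

## Step count and risks

Total step count: 23. Longest linear sequence: 23 steps (the route is linear from 1; 8 and 14 are bought).

**Step 21 (key step).** Lewis-acid activation could be diverted before the shift occurs: loss of the tert-butyl ester, acetyl transfer to the tertiary hydroxyl, or self-condensation of the hydroxy aldehyde. Fallback: insert C2 at the ketone stage by a different one-carbon ring enlargement. Setting out from ketone 25, Me3SiCHN2 with Me3Al (the less substituted α-carbon C1 migrates; protodesilylation on work-up) should give the ring-enlarged decalin-3-one F1. HF·pyridine would then free the diol F2, and Ac2O in pyridine would give the diacetate F3. Riley oxidation of the C2 methylene with SeO2 leads to dione 32, which loses acetic acid with Et3N and rejoins the route at 33. The price is that this insertion, unlike the ketol shift, is not regioconvergent.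

**Step 6.** Facial selectivity may be poor for a 3,3-disubstituted allyl ester, or the boron enolate may rearrange too slowly; either would give 11 mixed with its (2R,3S) isomer, which cannot be separated because C13 is remote. Fallback: give up reagent control and separate covalent diastereomers. From 9, a lithium-enolate Ireland–Claisen rearrangement (LiN(iPr)2, Me3SiCl, THF–DMPU, which also places the methyl cis to the O-metal bond) would give 11 together with the (2R,3S,6R) acid F4. Acylation of (S)-4-benzyloxazolidin-2-one through the pivalic mixed anhydride gives imide F5 (from 11) and imide F6 (from F4), whose differing centres now sit next to the auxiliary and should separate on silica. LiBH4 reduction of F5 gives alcohol 12 directly.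

**Step 9.** The Felkin preference may be weak in the cyclic allenylzinc transition state, and some allenyl carbinol may form. Fallback: recycle rather than discard. The (4R) epimer F7, formed from 13 beside 16 and separable from it, is inverted by a Mitsunobu reaction with 4-nitrobenzoic acid (PPh3, diisopropyl azodicarboxylate) to the (4S) ester F8, and K2CO3 in MeOH releases 16.

**Step 14.** The hindered vinyl group on the quaternary C9 may insert slowly into the cobalt complex of a 1,7-enyne, so that decomplexation or alkyne oligomerisation takes over; a boat pathway could also erode the C10 selectivity. Fallback: change the one-carbon partner. Cyclisation of 20 with 2,6-dimethylphenyl isocyanide mediated by Ni(cod)2 (zerovalent nickel) and PBu3 should give, through a nickelacycle, the bicyclic N-aryl imine F9. Mild hydrolysis (oxalic acid, wet THF) then returns enone 22.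

**Step 15.** Capture of the copper–lithium enolate by formaldehyde may be incomplete or reversible (proton quench, retro-aldol, double hydroxymethylation). Fallback: separate the two events. Me2CuLi addition to 22 in the presence of Me3SiCl gives the isolable trimethylsilyl enol ether F10, whose C3=C4 position is fixed by the conjugate addition. A Mukaiyama hydroxymethylation with aqueous formaldehyde and Sc(OTf)3 then gives 24.

## Further compounds

F1 | step 21 | ring-enlarged 4-[(tert-butyldimethylsilyloxy)methyl] cis-decalin-3-one, 7-OTBS, tert-butyl ester (5S,7S,8S,9R,10R,13R; C4 epimers) | CC(C)(C)[Si](C)(C)OCC1C(=O)CC[C@@H]2[C@@](C)(CC[C@@H](C)CC(=O)OC(C)(C)C)[C@H](C)[C@@H](O[Si](C)(C)C(C)(C)C)C[C@]12C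
F2 | step 21 | 7-hydroxy-4-(hydroxymethyl) cis-decalin-3-one, tert-butyl ester (same descriptors) | OCC1C(=O)CC[C@@H]2[C@@](C)(CC[C@@H](C)CC(=O)OC(C)(C)C)[C@H](C)[C@@H](O)C[C@]12C
F3 | step 21 | 7-acetoxy-4-(acetoxymethyl) cis-decalin-3-one, tert-butyl ester (same descriptors) | CC(=O)OCC1C(=O)CC[C@@H]2[C@@](C)(CC[C@@H](C)CC(=O)OC(C)(C)C)[C@H](C)[C@@H](OC(C)=O)C[C@]12C
F4 | step 6 | (2R,3S,6R)-8-[(tert-butyldimethylsilyl)oxy]-3-ethenyl-2,3,6-trimethyloctanoic acid | C=C[C@](C)(CC[C@@H](C)CCO[Si](C)(C)C(C)(C)C)[C@@H](C)C(=O)O
F5 | step 6 | (4S)-4-benzyl-3-[(2S,3R,6R)-8-(tert-butyldimethylsilyloxy)-3-ethenyl-2,3,6-trimethyloctanoyl]oxazolidin-2-one | C=C[C@@](C)(CC[C@@H](C)CCO[Si](C)(C)C(C)(C)C)[C@H](C)C(=O)N1[C@@H](Cc2ccccc2)COC1=O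
F6 | step 6 | (4S)-4-benzyl-3-[(2R,3S,6R)-8-(tert-butyldimethylsilyloxy)-3-ethenyl-2,3,6-trimethyloctanoyl]oxazolidin-2-one | C=C[C@](C)(CC[C@@H](C)CCO[Si](C)(C)C(C)(C)C)[C@@H](C)C(=O)N1[C@@H](Cc2ccccc2)COC1=O
F7 | step 9 | (4R,5S,6R,9R)-11-[(tert-butyldimethylsilyl)oxy]-6-ethenyl-5,6,9-trimethylundec-1-yn-4-ol | C=C[C@@](C)(CC[C@@H](C)CCO[Si](C)(C)C(C)(C)C)[C@H](C)[C@H](O)CC#C
F8 | step 9 | (4S,5S,6R,9R)-11-[(tert-butyldimethylsilyl)oxy]-6-ethenyl-5,6,9-trimethylundec-1-yn-4-yl 4-nitrobenzoate | C=C[C@@](C)(CC[C@@H](C)CCO[Si](C)(C)C(C)(C)C)[C@H](C)[C@@H](OC(=O)c1ccc(cc1)[N+](=O)[O-])CC#C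
F9 | step 14 | N-(2,6-dimethylphenyl) imine of hydrindenone 22 | Cc1cccc(C)c1N=C1C[C@@H]2[C@@](C)(CC[C@@H](C)CC(=O)OC(C)(C)C)[C@H](C)[C@@H](O[Si](C)(C)C(C)(C)C)CC2=C1
F10 | step 15 | trimethylsilyl C3=C4 enol ether of the 5-methyl cis-hydrindan-3-one (5S,7S,8S,9R,10R,13R) | C1=C(O[Si](C)(C)C)C[C@@H]2[C@@](C)(CC[C@@H](C)CC(=O)OC(C)(C)C)[C@H](C)[C@@H](O[Si](C)(C)C(C)(C)C)C[C@]12C
A1 | alternative 1 | methyl (2E,8E,10Z)-10-[(tert-butyldimethylsilyl)oxy]-2,8-dimethyl-4-oxododeca-2,8,10-trienoate | COC(=O)/C(C)=C/C(=O)CCC/C(C)=C/C(O[Si](C)(C)C(C)(C)C)=C/C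
A2 | alternative 1 | cis-fused C1-keto octalin silyl enol ether with the C11 methyl ester | C1CCC(=O)[C@@H]2[C@@](C)(C(=O)OC)[C@H](C)C(O[Si](C)(C)C(C)(C)C)=C[C@]12C
A3 | alternative 2 | 1-(1-methyl-4-oxocyclohexa-2,5-dien-1-yl)butane-2,3-dione | CC(=O)C(=O)CC1(C)C=CC(=O)C=C1
A4 | alternative 2 | cis-fused ring A 2,3-dione with a ring B enone | C1C(=O)C(=O)C[C@@H]2CC(=O)C=C[C@]12C
A5 | alternative 3 | cis-clerodane-type C4=C5 octal-3-one, 7-OTBS, tert-butyl ester | O=C1CC[C@@H]2[C@@](C)(CC[C@@H](C)CC(=O)OC(C)(C)C)[C@H](C)[C@@H](O[Si](C)(C)C(C)(C)C)CC2=C1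
A6 | alternative 3 | cis-fused 4-methylene-5-methyl decalin-3-one, 7-OTBS, tert-butyl ester | C=C1C(=O)CC[C@@H]2[C@@](C)(CC[C@@H](C)CC(=O)OC(C)(C)C)[C@H](C)[C@@H](O[Si](C)(C)C(C)(C)C)C[C@]12C
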